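Fractions of the charge give the quick number asked for, and their logarithms carry it to other recipes.

- violet: starting material 0.10 M; coupling partner 1.05 equiv; protic impurity 0.10 M; the very flask that is asked about, followed so far
- flask: starting material 0.10 M; coupling partner 1.05 equiv; protic impurity 0.100 M; time 15 d

violet run (percent of the starting material charged)

| time / d | starting material / % | target / % |
|---|---|---|
| 0.250 | 1.6 | 35.0 |
| 0.333 | 0.3 | 45.1 |
| 0.500 | 0.9 | 55.8 |
| 0.833 | 0 | 65.9 |
| 1.25 | 0.1 | 67.9 |
| 2.08 | 0 | 69.9 |
| 3.00 | 0 | 68.3 |

(standard deviation of a reading: 1 percentage point)

- why nothing more happens at 15 d, or that something still does (forward and back rates have come level / it is still moving / all of the starting material has reacted / the coupling partner has run out first)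
- share of the starting material used up at 15 d
- target at 15 d, in percent of the starting material charged

- a reading or a percentage of target counts all its forms, free or not
- the reaction counts as stopped when no species that holds the starting material changes by six tenths of a point or more over the second half of the time

The violet run is this flask followed so far. Its starting material reads 0 % at 0.833 d, and its target stays flat from 1.25 d on, averaging 68.7 %. This reckoning assumes that each point of target cost one of coupling partner and that the protic impurity took the missing share, which this one run does not show. Coupling partner then survives as a fraction 34.6 % of its charge and protic impurity as 68.7 %. When two reagents are each used up by one second-order step on the same substrate, at constant volume and temperature, the logarithms of their surviving fractions keep a constant ratio, read here, with the scatter of the plateau, as 2.83: the selectivity factor. On these fractions both reagents survive, so starting material is the limiting reagent, and this reckoning expects the flask to stop with target near 68.7 % at 15 d.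

The forecast gives all of the starting material has reacted, 100 % used up and 69 % target, on the ground that “the simplest reading is that the reaction stopped because everything has reacted”.

The flask gives all of the starting material has reacted, with 100 % used up and 69.4 % target.

    intermediate → target (k = 0.160 h⁻¹)
    starting material + protic impurity → quenched substrate (k = 2.40 M⁻¹ h⁻¹)
    crystals ⇌ target, rate k3*(cs3 - [target]) while solid is left; crystals form when [target] > cs3 (solubility = 1.20 mM, k = 67.0 h⁻¹)
    starting material + coupling partner → intermediate + released group (k = 7.50 M⁻¹ h⁻¹)
    target ⇌ isomer of the product (K = 0.690, k = 0.180 h⁻¹)

At 15 d this flask holds 33 % of its coupling partner and 70 % of its protic impurity, a logarithm ratio of 3.11 beside the 2.83 read earlier. The neighbour charged with 0.25 M of starting material has its protic impurity at 0.400 equiv and ends with 59.8 % of it. That fraction raised to the power 2.83 gives 23.3 % of coupling partner left, and the neighbour holds 20.1 %. The partner so consumed reckons to 80.5 % target, and the neighbour's target stands at 83.6 %.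

The numbers in the tables were generated by integration with constants of no real substance; noise was put on by code.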